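**Retrosynthetic overview**
- The target is the 7-O-allyl ether of 8-methoxycoumarin carrying an anti-5,6-diol. The coumarin bicycle is bought intact as daphnetin, so no ring is formed in the route.
- Key disconnection C5–C6, made last. Both carbons are carbonyl-level: C5 of a homoallylic alcohol (aldehyde formed in situ) and the carbonyl carbon of methacrolein. The methacrolein carbon is reversed in polarity as a 1-(benzoyloxy)-2-methylallyl iridium nucleophile (an α-oxy carbanion), which sets both stereocentres in one step.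
- O7–C1 ether: Williamson alkylation of the more acidic 7-OH of daphnetin with an allylic chloride, then 8-O-methylation in the same pot.
- C1 and the (E)-C2=C3 bond: Negishi carboalumination/hydroxymethylation of but-3-yn-1-ol, then allylic-selective chlorination.
- No protecting groups.

Assumption: the facial sense of the [Ir(cod)Cl]2/(R)-SEGPHOS catalyst is taken, from memory, to follow the parent allyl and (α-benzoyloxy)allyl couplings of this catalyst class ((R)-ligand gives the 5S carbinol); if the first run gives the mirror image, (S)-SEGPHOS is used with nothing else changed.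

**Route**

Step 1
Reactants: 1 but-3-yn-1-ol
Product: 4 (2E)-3-methylpent-2-ene-1,5-diol, via vinylalane 2 (not isolated), via lithium alanate 3 (not isolated)
Conditions: Me3Al (3.0 equiv), Cp2ZrCl2 (0.25 equiv), CH2Cl2, 0 °C to rt, 16 h; volatiles removed in vacuo; hexane/THF, nBuLi (1.1 equiv), -78 to 0 °C; (CH2O)n (4 equiv), rt, 3 h; cold 1 M HCl
Reagents that add atoms: trimethylaluminium, C[Al](C)C; paraformaldehyde (reacts as formaldehyde), C=O
Why: Negishi zirconium-catalysed carboalumination adds Me and Al syn across the terminal alkyne (Me to the internal carbon), which fixes the E geometry, and the alkenyl alanate transfers its alkenyl group to formaldehyde with retention.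

Step 2
Reactants: 4 (2E)-3-methylpent-2-ene-1,5-diol
Product: 5 (3E)-5-chloro-3-methylpent-3-en-1-ol
Conditions: NCS (1.1 equiv), Me2S (1.2 equiv), CH2Cl2, -25 to 0 °C, 2 h
Reagents that add atoms: N-chlorosuccinimide, O=C1CCC(=O)N1Cl
Why: Corey–Kim halogenation: only the allylic alkoxysulfonium salt is displaced by chloride (SN2 at the primary allylic carbon, no transposition, E geometry untouched), while the saturated primary hydroxyl returns unchanged on work-up; the E geometry also prevents cyclisation of the chloro alcohol.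

Step 3
Reactants: 5 (3E)-5-chloro-3-methylpent-3-en-1-ol; 6 daphnetin (7,8-dihydroxy-2H-chromen-2-one)
Product: 8 7-{[(2E)-5-hydroxy-3-methylpent-2-en-1-yl]oxy}-8-methoxy-2H-chromen-2-one, via monoalkylated daphnetin 7 (not isolated)
Conditions: 6 (1.1 equiv), KHCO3 (1.2 equiv), KI (0.1 equiv), DMF, 40 °C, 12 h; then K2CO3 (2.0 equiv), MeI (3.0 equiv), rt, 6 h
Reagents that add atoms: iodomethane, CI
Why: Williamson etherification under pKa control: hydrogencarbonate ionises only the 7-OH (vinylogous to the lactone carbonyl), which is alkylated by SN2 without allylic transposition, and the remaining 8-phenol is then methylated by MeI/K2CO3 while the aliphatic hydroxyl stays inert.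

Step 4
Reactants: 9 methacrolein (2-methylprop-2-enal)
Product: 10 2-methylprop-2-ene-1,1-diyl dibenzoate
Conditions: Bz2O (1.05 equiv), FeCl3 (2 mol%), CH2Cl2, 0 °C to rt, 4 h
Reagents that add atoms: benzoic anhydride, O=C(OC(=O)c1ccccc1)c1ccccc1
Why: Lewis-acid-catalysed acylal (gem-diester) formation by 1,2-addition of the anhydride across the aldehyde C=O, as for the known methacrolein diacetate; no stereocentre is formed.

Step 5
Reactants: 8 7-{[(2E)-5-hydroxy-3-methylpent-2-en-1-yl]oxy}-8-methoxy-2H-chromen-2-one; 10 2-methylprop-2-ene-1,1-diyl dibenzoate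
Product: 13 7-{[(2E,5S,6R)-5,6-dihydroxy-3,7-dimethylocta-2,7-dien-1-yl]oxy}-8-methoxy-2H-chromen-2-one (target), via transient aldehyde 11 (not isolated), via C6 monobenzoate 12 (not isolated)
Conditions: 10 (2.0 equiv), [Ir(cod)Cl]2 (2.5 mol%), (R)-SEGPHOS (5 mol%), 4-cyano-3-nitrobenzoic acid (10 mol%), Cs2CO3 (20 mol%), degassed THF (1 M), 90 °C, sealed tube, 48 h; then MeOH, K2CO3 (2.5 equiv), 0 °C to rt, 1 h; aq. NaH2PO4 work-up (pH 4)
Reagents that add atoms: none
Why: Proposed new method: the iridium-catalysed transfer-hydrogenative anti-(α-benzoyloxy)allylation of primary alcohols (known with the acrolein gem-dibenzoate, and 2-substituted donors such as methallyl chloride are known to ionise) is extended to the 2-methyl gem-dibenzoate; the cyclometalated monovalent iridium C,O-benzoate complex dehydrogenates 8 to aldehyde 11 and ionises 10 to a trivalent 1-(benzoyloxy)-2-methylallyl iridium species in which the former carbonyl carbon of methacrolein is nucleophilic, its (E)-σ-allyl form adds through a closed chair transition state to give the anti (5S,6R) pair, (R)-SEGPHOS selects the aldehyde face (C5 S), the benzoic acid released buffers the medium so that 11 stays at a low stationary concentration, and catalytic-methoxide transesterification then frees the diol.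

**Compound list**
1 | but-3-yn-1-ol | C#CCCO | starting material
2 | [(1E)-4-(dimethylalumanyloxy)-2-methylbut-1-en-1-yl]dimethylalumane (vinylalane) | C[Al](C)OCC/C(C)=C/[Al](C)C | intermediate
3 | lithium butyl[(1E)-4-(dimethylalumanyloxy)-2-methylbut-1-en-1-yl]dimethylaluminate | [Li+].CCCC[Al-](C)(C)/C=C(C)/CCO[Al](C)C | intermediate
4 | (2E)-3-methylpent-2-ene-1,5-diol | OC/C=C(C)/CCO | intermediate
5 | (3E)-5-chloro-3-methylpent-3-en-1-ol | OCC/C(C)=C/CCl | intermediate
6 | daphnetin, 7,8-dihydroxy-2H-chromen-2-one | O=c1ccc2ccc(O)c(O)c2o1 | starting material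
7 | 8-hydroxy-7-{[(2E)-5-hydroxy-3-methylpent-2-en-1-yl]oxy}-2H-chromen-2-one | OCC/C(C)=C/COc1ccc2ccc(=O)oc2c1O | intermediate
8 | 7-{[(2E)-5-hydroxy-3-methylpent-2-en-1-yl]oxy}-8-methoxy-2H-chromen-2-one | OCC/C(C)=C/COc1ccc2ccc(=O)oc2c1OC | intermediate
9 | methacrolein, 2-methylprop-2-enal | C=C(C)C=O | starting material
10 | 2-methylprop-2-ene-1,1-diyl dibenzoate | C=C(C)C(OC(=O)c1ccccc1)OC(=O)c1ccccc1 | intermediate
11 | (3E)-5-[(8-methoxy-2-oxo-2H-chromen-7-yl)oxy]-3-methylpent-3-enal | O=CC/C(C)=C/COc1ccc2ccc(=O)oc2c1OC | intermediate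
12 | (3R,4S,6E)-4-hydroxy-8-[(8-methoxy-2-oxo-2H-chromen-7-yl)oxy]-2,6-dimethylocta-1,6-dien-3-yl benzoate | C=C(C)[C@@H](OC(=O)c1ccccc1)[C@@H](O)C/C(C)=C/COc1ccc2ccc(=O)oc2c1OC | intermediate
13 | 7-{[(2E,5S,6R)-5,6-dihydroxy-3,7-dimethylocta-2,7-dien-1-yl]oxy}-8-methoxy-2H-chromen-2-one | C=C(C)[C@@H](O)[C@@H](O)C/C(C)=C/COc1ccc2ccc(=O)oc2c1OC | target

**Step count**
Total: 5 steps. Longest linear sequence: 4 steps (1 → 4 → 5 → 8 → 13); step 4 is a one-step side branch.

**Steps most likely to fail**

Step 5 (key coupling). Failure modes: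
- Aldehyde 11 may lose the coumarin phenoxide by vinylogous E1cB, or its alkene may move into conjugation.
- The allyl aryl ether may itself be ionised by the catalyst.
- The 2-methyl donor may ionise slowly or give a lower anti ratio, because the 2-methyl group weakens the E preference of the allyl unit.

Fallback, setting out from 10 and coming back at 13: the same coupling is run first, on a partner with no aryloxide and no lactone. Bought 4-(trimethylsilyl)but-3-yn-1-ol F1 is coupled with 10 under the step 5 conditions, passing through 4-(trimethylsilyl)but-3-ynal F2 and (3R,4S)-4-hydroxy-2-methyl-7-(trimethylsilyl)hept-1-en-6-yn-3-yl benzoate F3. K2CO3/MeOH then removes the benzoate and the C-silyl group to give (3R,4S)-2-methylhept-1-en-6-yne-3,4-diol F4. Carboalumination and hydroxymethylation as in step 1 (Me3Al 5 equiv, Cp2ZrCl2; nBuLi; (CH2O)n) proceed through the tris-aluminium alkenylalane F5 and its lithium alanate F6 to (2E,5S,6R)-3,7-dimethylocta-2,7-diene-1,5,6-triol F7. Corey–Kim chlorination of the primary allylic hydroxyl gives (3R,4S,6E)-8-chloro-2,6-dimethylocta-1,6-diene-3,4-diol F8. This alkylates 6 under the step 3 conditions to 7-{[(2E,5S,6R)-5,6-dihydroxy-3,7-dimethylocta-2,7-dien-1-yl]oxy}-8-hydroxy-2H-chromen-2-one F9, and MeI/K2CO3 then gives 13. This fallback removes the substrate-related risks only; the donor risk remains.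

Step 3 (regioselective 7-O-alkylation in one pot). Failure mode: alkylation at O-8 or double alkylation of daphnetin.

Fallback, setting out from 5 and coming back at 8: the methoxy group is put in place before the coumarin exists, so no selectivity is needed. Bought 2-methoxybenzene-1,3-diol F10 is condensed with ethyl propiolate (ZnCl2, dioxane, 100 °C; Pechmann-type hydroarylation and lactonisation, one product because the ring is symmetric) to 7-hydroxy-8-methoxy-2H-chromen-2-one F11. Its only phenol is alkylated with 5 (K2CO3, KI, DMF, rt) to give 8.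

Step 1 (hydroxymethylation of the alanate). Failure mode: low yield from the alanate in the presence of the aluminium alkoxide, or competing alkyl transfer.

Fallback, setting out from vinylalane 2 and coming back at 4: C1 is introduced at the ester oxidation level, which needs no ate complex. Vinylalane 2 is acylated directly with ethyl chloroformate (CH2Cl2, 0 °C to rt) to ethyl (2E)-5-hydroxy-3-methylpent-2-enoate F12; the E geometry prevents lactonisation. Reduction with iBu2AlH (3.5 equiv, CH2Cl2, -78 °C) gives 4.

**Further compounds**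
F1 | step 5 | 4-(trimethylsilyl)but-3-yn-1-ol (bought) | C[Si](C)(C)C#CCCO
F2 | step 5 | 4-(trimethylsilyl)but-3-ynal (transient) | C[Si](C)(C)C#CCC=O
F3 | step 5 | (3R,4S)-4-hydroxy-2-methyl-7-(trimethylsilyl)hept-1-en-6-yn-3-yl benzoate | C=C(C)[C@@H](OC(=O)c1ccccc1)[C@@H](O)CC#C[Si](C)(C)C
F4 | step 5 | (3R,4S)-2-methylhept-1-en-6-yne-3,4-diol | C=C(C)[C@@H](O)[C@@H](O)CC#C
F5 | step 5 | tris-aluminium alkenylalane of F4 (O,O-bis(dimethylalumanyl), C-dimethylalumanyl) | C=C(C)[C@@H](O[Al](C)C)[C@@H](O[Al](C)C)C/C(C)=C/[Al](C)C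
F6 | step 5 | lithium butyl alanate of F5 | C=C(C)[C@@H](O[Al](C)C)[C@@H](O[Al](C)C)C/C(C)=C/[Al-](C)(C)CCCC.[Li+]
F7 | step 5 | (2E,5S,6R)-3,7-dimethylocta-2,7-diene-1,5,6-triol | C=C(C)[C@@H](O)[C@@H](O)C/C(C)=C/CO
F8 | step 5 | (3R,4S,6E)-8-chloro-2,6-dimethylocta-1,6-diene-3,4-diol | C=C(C)[C@@H](O)[C@@H](O)C/C(C)=C/CCl
F9 | step 5 | 7-{[(2E,5S,6R)-5,6-dihydroxy-3,7-dimethylocta-2,7-dien-1-yl]oxy}-8-hydroxy-2H-chromen-2-one | C=C(C)[C@@H](O)[C@@H](O)C/C(C)=C/COc1ccc2ccc(=O)oc2c1O
F10 | step 3 | 2-methoxybenzene-1,3-diol (bought) | COc1c(O)cccc1O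
F11 | step 3 | 7-hydroxy-8-methoxy-2H-chromen-2-one | COc1c(O)ccc2ccc(=O)oc12
F12 | step 1 | ethyl (2E)-5-hydroxy-3-methylpent-2-enoate | CCOC(=O)/C=C(C)/CCO
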